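**Plan**
1. Retrosynthetic cuts, in order: the oxolane C4–O(C7) bond together with the C3–OH bond (last ring); C10–C11 of the 14-membered carbocycle; C13–C14 and C12–CH3; C15–CH3, C1–C15, the lactone O–C16 bond and C1–C2; C7–C8.
2. Forward: geranyl acetate supplies C2–C7 with the (3E)-alkene; crotylboration adds C8–C10; acetate aldol, Fráter–Seebach glyoxylate aldol with lactonisation (ring 1, γ-lactone) and enolate methylation follow; propargylation and carboalumination add C11–C13; B-alkyl Suzuki coupling closes the carbocycle (ring 2); oxidative cyclisation closes the oxolane (ring 3, last).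
3. Enabling feature: the oxolane (O, C4, C5, C6, C7) is 2,5-trans and the adjacent C3 carries a hydroxyl syn to the ring oxygen. In the ring-opened form the C7 hydroxyl is bishomoallylic to the (3E)-C3=C4 alkene (C7–C6–C5–C4=C3) inside the 14-membered ring, which is the retron of a hydroxyl-directed rhenium-oxo syn-oxidative cyclisation.
4. Stereochemistry: C7/C8 from Brown (Z)-crotylboration; C2 from the (S)-HYTRA acetate aldol; C1 from Fráter–Seebach anti induction by C2; C15 from lactone-enolate methylation trans to C1; C3/C4 from the key step (C7 plus E geometry); 3E from geranyl acetate, 11E from syn-carboalumination.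

Key step: step 18

Remark 1: locants C1–C20 are the cembrane locants of the target (C1 lactone CH next to the C14 ketone, C2 lactone O–CH, C3 carbinol, C4/C7 oxolane carbons, C8 CH(CH3), C11=C12, C15 C(OH)CH3, C16 lactone C=O); the target is (1S,2S,3R,4R,7R,8R,15S,11E). TBS = tert-butyldimethylsilyl; "dienyl" = (1E,5R,6R)-5-(TBS-oxy)-2,6-dimethylocta-1,7-dien-1-yl.
Remark 2: C15 in 15–19 and C14 in 25–29 are carried as epimer mixtures, because each centre is made planar later (step 11, step 16); their SMILES leave that centre open.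

**Route**

Step 1
Reactants: 1 geranyl acetate
Product: 2 (2E)-3-methyl-6-oxohex-2-en-1-yl acetate
Conditions: O3 (1.0 equiv), CH2Cl2/pyridine, −78 °C; then Me2S, −78 °C → rt
Reagents that add atoms: ozone, [O-][O+]=O
Why: Criegee ozonolysis should cleave only the electron-rich 6,7-alkene, because the 2,3-alkene is deactivated by the allylic acetate, so the (E)-trisubstituted alkene (future C3=C4) is kept.

Step 2
Reactants: 2 (2E)-3-methyl-6-oxohex-2-en-1-yl acetate; 3 cis-but-2-ene
Product: 6 (2E,6R,7R)-6-hydroxy-3,7-dimethylnona-2,8-dien-1-yl acetate, via crotylborane 4 (not isolated), via borinate ester 5 (not isolated)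
Conditions: 3, KOtBu, n-BuLi, THF, −78 → −45 °C; (−)-Ipc2BOMe [from (+)-α-pinene], −78 °C; BF3·OEt2; then 2, −78 °C; NaBO3·4H2O, THF/H2O, rt
Reagents that add atoms: none
Why: Brown crotylboration through a Zimmerman–Traxler chair, in which the (Z)-crotyl geometry gives the syn relationship and the isopinocampheyl groups from (+)-α-pinene select the aldehyde face that gives 6R,7R (C7 and C8 of the target), the perborate work-up sparing the acetate.

Step 3
Reactants: 6 (2E,6R,7R)-6-hydroxy-3,7-dimethylnona-2,8-dien-1-yl acetate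
Product: 7 (2E,6R,7R)-6-(TBS-oxy)-3,7-dimethylnona-2,8-dien-1-yl acetate
Conditions: TBSCl, imidazole, DMF, rt
Reagents that add atoms: tert-butyldimethylsilyl chloride, CC(C)(C)[Si](C)(C)Cl
Why: Standard imidazole-promoted silylation protects the C7 hydroxyl for the base-mediated steps ahead without touching a stereocentre.

Step 4
Reactants: 7 (2E,6R,7R)-6-(TBS-oxy)-3,7-dimethylnona-2,8-dien-1-yl acetate
Product: 8 (2E,6R,7R)-6-(TBS-oxy)-3,7-dimethylnona-2,8-dien-1-ol
Conditions: K2CO3 (0.2 equiv), MeOH, 0 °C → rt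
Reagents that add atoms: none
Why: Base-catalysed transesterification to methanol removes the primary allylic acetate while the silyl ether is stable.

Step 5
Reactants: 8 (2E,6R,7R)-6-(TBS-oxy)-3,7-dimethylnona-2,8-dien-1-ol
Product: 9 (2E,6R,7R)-6-(TBS-oxy)-3,7-dimethylnona-2,8-dienal
Conditions: MnO2, CH2Cl2, rt
Reagents that add atoms: none
Why: MnO2 oxidises the allylic alcohol chemoselectively to the enal with retention of the E geometry.

Step 6
Reactants: 9 (2E,6R,7R)-6-(TBS-oxy)-3,7-dimethylnona-2,8-dienal; 10 (S)-2-hydroxy-1,2,2-triphenylethyl acetate [(S)-HYTRA]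
Product: 11 (1S)-2-hydroxy-1,2,2-triphenylethyl (3S,4E,8R,9R)-8-(TBS-oxy)-3-hydroxy-5,9-dimethylundeca-4,10-dienoate
Conditions: 10, LDA (2.2 equiv), THF, −78 → 0 °C; MgBr2·OEt2, −78 °C; then 9, THF/2-methylbutane, −125 °C; H2O
Reagents that add atoms: none
Why: HYTRA acetate aldol, in which the magnesium enolate of the doubly deprotonated auxiliary ester adds 1,2 to the enal with auxiliary control of the aldehyde face and should set the 3S carbinol (C2 of the target) and form the C1–C2 bond.

Step 7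
Reactants: 11 (1S)-2-hydroxy-1,2,2-triphenylethyl (3S,4E,8R,9R)-8-(TBS-oxy)-3-hydroxy-5,9-dimethylundeca-4,10-dienoate
Product: 12 (3S,4E,8R,9R)-8-(TBS-oxy)-3-hydroxy-5,9-dimethylundeca-4,10-dienoic acid
Conditions: LiOH·H2O, THF/MeOH/H2O, rt; then 1 M HCl to pH 3
Reagents that add atoms: lithium hydroxide, [Li+].[OH-]
Why: Saponification at room temperature releases the β-hydroxy acid and the recoverable auxiliary diol without retro-aldol cleavage.

Step 8
Reactants: 12 (3S,4E,8R,9R)-8-(TBS-oxy)-3-hydroxy-5,9-dimethylundeca-4,10-dienoic acid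
Product: 13 tert-butyl (3S,4E,8R,9R)-8-(TBS-oxy)-3-hydroxy-5,9-dimethylundeca-4,10-dienoate
Conditions: tert-butyl 2,2,2-trichloroacetimidate, cyclohexane/CH2Cl2, rt
Reagents that add atoms: tert-butyl 2,2,2-trichloroacetimidate, CC(C)(C)OC(=N)C(Cl)(Cl)Cl
Why: Imidate esterification, in which only the carboxylic acid is acidic enough to activate the imidate, so the secondary alcohol stays free for the dianion chemistry.

Step 9
Reactants: 13 tert-butyl (3S,4E,8R,9R)-8-(TBS-oxy)-3-hydroxy-5,9-dimethylundeca-4,10-dienoate; 14 ethyl glyoxylate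
Product: 16 tert-butyl 4-hydroxy-5-oxo-2-dienyl-oxolane-3-carboxylate (2,3-cis; oxolane C2 and C3 configured as C2 and C1 of 34; C4 = C15 both epimers), via aldol diol diester 15 (not isolated)
Conditions: LDA (2.2 equiv), THF, −78 → −20 °C; 14 (freshly distilled), −78 °C; AcOH; then PPTS (cat.), CH2Cl2, rt
Reagents that add atoms: none
Why: Fráter–Seebach reaction, in which the lithium-chelated alkoxide–enolate dianion is attacked anti to the C2 alkoxide and so sets C1, after which the C2 hydroxyl closes the γ-lactone on the glyoxylate ester and places the C1 and C2 substituents cis.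

Step 10
Reactants: 16 tert-butyl 4-hydroxy-5-oxo-2-dienyl-oxolane-3-carboxylate
Product: 19 4-(TBS-oxy)-5-oxo-2-dienyl-oxolane-3-carboxylic acid (2,3-cis; C4 epimers), via silyl ether ester 17 (not isolated), via trimethylsilyl ester 18 (not isolated)
Conditions: TBSOTf (1.3 equiv), 2,6-lutidine, CH2Cl2, −78 → 0 °C; then TMSOTf (2 equiv), rt; then THF/AcOH/H2O
Reagents that add atoms: tert-butyldimethylsilyl triflate, CC(C)(C)[Si](C)(C)OS(=O)(=O)C(F)(F)F
Why: Silyl triflate chemistry first silylates the C15 hydroxyl and then cleaves the tert-butyl ester by O-silylation and loss of isobutene, the labile silyl ester being hydrolysed on work-up while the silyl ethers and the lactone stay.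

Step 11
Reactants: 19 4-(TBS-oxy)-5-oxo-2-dienyl-oxolane-3-carboxylic acid
Product: 20 4-(TBS-oxy)-4-methyl-5-oxo-2-dienyl-oxolane-3-carboxylic acid (C1, C2 and C15 configured as in 34)
Conditions: NaN(SiMe3)2 (2.3 equiv), THF, −78 °C; MeI; then aq. HCl to pH 3
Reagents that add atoms: iodomethane, CI
Why: Alkylation of the carboxylate/lactone-enolate dianion, in which methyl iodide enters the planar C15 enolate trans to the C1 carboxylate and the C2 side chain, so that the silyloxy group ends cis to C14 as in the target.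

Step 12
Reactants: 20 4-(TBS-oxy)-4-methyl-5-oxo-2-dienyl-oxolane-3-carboxylic acid
Product: 22 4-(TBS-oxy)-4-methyl-5-oxo-2-dienyl-oxolane-3-carbaldehyde (C14 aldehyde), via acid chloride 21 (not isolated)
Conditions: 1-chloro-N,N,2-trimethylprop-1-en-1-amine, CH2Cl2, 0 °C → rt; then LiAlH(OtBu)3 (1.1 equiv), THF, −78 °C
Reagents that add atoms: none
Why: Neutral acid chloride formation followed by reduction with the hindered alkoxyaluminium hydride at low temperature should stop at the aldehyde and leave the lactone, the silyl ethers and the C1 stereocentre untouched.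

Step 13
Reactants: 22 4-(TBS-oxy)-4-methyl-5-oxo-2-dienyl-oxolane-3-carbaldehyde; 23 propargyl bromide
Product: 25 homopropargylic alcohol, i.e. 22 with C14 as CH(OH)CH2C≡CH (C14 epimers), via allenylzinc bromide 24 (not isolated)
Conditions: 23, Zn dust, THF, 0 °C → rt; H2O
Reagents that add atoms: none
Why: Barbier propargylation, in which the allenylzinc reagent adds through its γ-carbon to give the homopropargylic alcohol and form C13–C14 under non-basic conditions that do not epimerise C1, the C14 configuration being irrelevant.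

Step 14
Reactants: 25 homopropargylic alcohol
Product: 27 (E)-alkenyl iodide, i.e. 25 with C11–C13 as CH2–C(CH3)=CH–I, via alkenylalane 26 (not isolated)
Conditions: AlMe3 (3.5 equiv), Cp2ZrCl2 (0.3 equiv), CH2Cl2, 0 °C → rt; then I2, THF, −30 °C; aqueous work-up
Reagents that add atoms: trimethylaluminium, C[Al](C)C; iodine, II
Why: Negishi zirconium-catalysed carboalumination adds methyl and aluminium syn across the terminal alkyne with methyl on C12, and iodinolysis with retention gives the 11E alkenyl iodide, the C14 hydroxyl being masked in the flask as its aluminium alkoxide.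

Step 15
Reactants: 27 (E)-alkenyl iodide
Product: 29 (3E,11E)-7,15-bis(TBS-oxy)-14-hydroxycembra-3,11-dien-16,2-olide (C1, C2, C7, C8, C15 as in 34; C14 epimers), via alkylborane 28 (not isolated)
Conditions: 9-BBN (3 equiv), THF, rt; then slow addition into Pd(dppf)Cl2 (0.2 equiv), AsPh3, Cs2CO3, DMF/THF/H2O, 50 °C, 2 mM
Reagents that add atoms: none
Why: B-alkyl Suzuki–Miyaura macrocyclisation, in which 9-BBN hydroborates only the monosubstituted C9=C10 alkene and palladium couples C10 with the alkenyl iodide with retention of the 11E geometry under high dilution, closing the 14-membered ring without touching a stereocentre.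

Step 16
Reactants: 29 (3E,11E)-7,15-bis(TBS-oxy)-14-hydroxycembra-3,11-dien-16,2-olide
Product: 30 (3E,11E)-7,15-bis(TBS-oxy)-14-oxocembra-3,11-dien-16,2-olide
Conditions: Dess–Martin periodinane, pyridine, CH2Cl2, 0 °C → rt
Reagents that add atoms: none
Why: Buffered Dess–Martin oxidation converts both C14 epimers into the one β,γ-unsaturated ketone without base, so the alkene does not move into conjugation and C1 is not epimerised.

Step 17
Reactants: 30 (3E,11E)-7,15-bis(TBS-oxy)-14-oxocembra-3,11-dien-16,2-olide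
Product: 31 (3E,11E)-7,15-dihydroxy-14-oxocembra-3,11-dien-16,2-olide
Conditions: HF·pyridine, THF/pyridine, 0 °C → rt
Reagents that add atoms: none
Why: Acidic fluoride cleaves both silyl ethers without the basic conditions that would eliminate or epimerise the β-acyloxy ketone.

Step 18
Reactants: 31 (3E,11E)-7,15-dihydroxy-14-oxocembra-3,11-dien-16,2-olide
Product: 34 CNP0264573.3, (11E)-4,7-epoxy-3,15-dihydroxy-14-oxocembr-11-en-16,2-olide (1S,2S,3R,4R,7R,8R,15S), via perrhenate ester 32 (not isolated), via cyclised rhenium ester 33 (not isolated)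
Conditions: Re2O7 (3 equiv), 2,6-lutidine (6 equiv), CH2Cl2, rt; then H2O
Reagents that add atoms: dirhenium heptoxide, O=[Re](=O)(=O)O[Re](=O)(=O)=O
Why: The C7 hydroxyl exchanges onto Re2O7 to give the perrhenate ester 32, whose O–Re=O unit adds suprafacially across the C3=C4 alkene five atoms away (concerted [3+2] addition, or [2+2] addition followed by migration of C4 from rhenium to the alkoxide oxygen), and the resulting pentavalent rhenium ester 33 is hydrolysed to the C3 alcohol. The closest known reaction type is the Kennedy oxidative cyclisation of 5-hydroxyalkenes (bishomoallylic alcohols) to trans-2,5-disubstituted 2-(hydroxyalkyl)oxolanes, which is established for secondary alcohols and trisubstituted alkenes. The oxolane (O, C4, C5, C6, C7) closes in the 5-exo mode by formation of the C4–O bond across the 14-membered carbocycle, C3 staying outside the new ring. C4 is controlled by C7, because in the chair-like metallacyclic transition state the C8 branch on C7 sits pseudo-equatorial and the oxygen reaches the alkene face that places C3 trans to C8 on the oxolane (4R from 7R), and C3 is controlled by the alkene geometry, because both oxygens are delivered to the same face of the (3E)-alkene (3R). The step needs site selectivity for C3=C4 over C11=C12 and for the C7 over the C15 hydroxyl: C11=C12 could only be reached through a six-membered ether transition state and the tertiary C15 hydroxyl only through a strained 2,5-dioxabicyclo[2.2.1]heptanone, whereas C7–OH with C3=C4 is the unstrained five-membered case. 2,6-Lutidine buffers the perrhenic acid so that the allylic C2–O lactone bond is not ionised and the β,γ-unsaturated ketone is not isomerised.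

**Compound list**

1 | geranyl acetate, (2E)-3,7-dimethylocta-2,6-dien-1-yl acetate | CC(=O)OC/C=C(\C)CCC=C(C)C | starting material
2 | (2E)-3-methyl-6-oxohex-2-en-1-yl acetate | CC(=O)OC/C=C(\C)CCC=O | intermediate
3 | cis-but-2-ene | C/C=C\C | starting material
4 | (Z)-but-2-en-1-yl-bis(isopinocampheyl)borane, isopinocampheyl groups from (+)-α-pinene | C/C=C\CB([C@@H]1C[C@@H]2C[C@H]([C@H]1C)C2(C)C)[C@@H]1C[C@@H]2C[C@H]([C@H]1C)C2(C)C | intermediate
5 | bis(isopinocampheyl)borinate ester of 6 | CC(=O)OC/C=C(\C)CC[C@@H](OB([C@@H]1C[C@@H]2C[C@H]([C@H]1C)C2(C)C)[C@@H]1C[C@@H]2C[C@H]([C@H]1C)C2(C)C)[C@H](C)C=C | intermediate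
6 | (2E,6R,7R)-6-hydroxy-3,7-dimethylnona-2,8-dien-1-yl acetate | CC(=O)OC/C=C(\C)CC[C@@H](O)[C@H](C)C=C | intermediate
7 | (2E,6R,7R)-6-(TBS-oxy)-3,7-dimethylnona-2,8-dien-1-yl acetate | CC(=O)OC/C=C(\C)CC[C@@H](O[Si](C)(C)C(C)(C)C)[C@H](C)C=C | intermediate
8 | (2E,6R,7R)-6-(TBS-oxy)-3,7-dimethylnona-2,8-dien-1-ol | OC/C=C(\C)CC[C@@H](O[Si](C)(C)C(C)(C)C)[C@H](C)C=C | intermediate
9 | (2E,6R,7R)-6-(TBS-oxy)-3,7-dimethylnona-2,8-dienal | O=C/C=C(\C)CC[C@@H](O[Si](C)(C)C(C)(C)C)[C@H](C)C=C | intermediate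
10 | (S)-2-hydroxy-1,2,2-triphenylethyl acetate, (S)-HYTRA | CC(=O)O[C@@H](c1ccccc1)C(O)(c1ccccc1)c1ccccc1 | starting material
11 | (1S)-2-hydroxy-1,2,2-triphenylethyl (3S,4E,8R,9R)-8-(TBS-oxy)-3-hydroxy-5,9-dimethylundeca-4,10-dienoate | O=C(C[C@H](O)/C=C(\C)CC[C@@H](O[Si](C)(C)C(C)(C)C)[C@H](C)C=C)O[C@@H](c1ccccc1)C(O)(c1ccccc1)c1ccccc1 | intermediate
12 | (3S,4E,8R,9R)-8-(TBS-oxy)-3-hydroxy-5,9-dimethylundeca-4,10-dienoic acid | OC(=O)C[C@H](O)/C=C(\C)CC[C@@H](O[Si](C)(C)C(C)(C)C)[C@H](C)C=C | intermediate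
13 | tert-butyl (3S,4E,8R,9R)-8-(TBS-oxy)-3-hydroxy-5,9-dimethylundeca-4,10-dienoate | CC(C)(C)OC(=O)C[C@H](O)/C=C(\C)CC[C@@H](O[Si](C)(C)C(C)(C)C)[C@H](C)C=C | intermediate
14 | ethyl glyoxylate (ethyl oxoacetate) | CCOC(=O)C=O | starting material
15 | aldol diol diester: 13 bearing CH(OH)CO2Et on C1, anti to the C2 hydroxyl (C15 epimers) | C=C[C@@H](C)[C@H](O[Si](C)(C)C(C)(C)C)CC/C(C)=C/[C@@H](O)[C@@H](C(O)C(=O)OCC)C(=O)OC(C)(C)C | intermediate
16 | tert-butyl 4-hydroxy-5-oxo-2-dienyl-oxolane-3-carboxylate, 2,3-cis (C2 and C1 as in 34; C15 epimers) | C=C[C@@H](C)[C@H](O[Si](C)(C)C(C)(C)C)CC/C(C)=C/[C@H]1OC(=O)C(O)[C@H]1C(=O)OC(C)(C)C | intermediate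
17 | tert-butyl 4-(TBS-oxy)-5-oxo-2-dienyl-oxolane-3-carboxylate, 2,3-cis (C15 epimers) | C=C[C@@H](C)[C@H](O[Si](C)(C)C(C)(C)C)CC/C(C)=C/[C@H]1OC(=O)C(O[Si](C)(C)C(C)(C)C)[C@H]1C(=O)OC(C)(C)C | intermediate
18 | trimethylsilyl 4-(TBS-oxy)-5-oxo-2-dienyl-oxolane-3-carboxylate, 2,3-cis (C15 epimers) | C=C[C@@H](C)[C@H](O[Si](C)(C)C(C)(C)C)CC/C(C)=C/[C@H]1OC(=O)C(O[Si](C)(C)C(C)(C)C)[C@H]1C(=O)O[Si](C)(C)C | intermediate
19 | 4-(TBS-oxy)-5-oxo-2-dienyl-oxolane-3-carboxylic acid, 2,3-cis (C15 epimers) | C=C[C@@H](C)[C@H](O[Si](C)(C)C(C)(C)C)CC/C(C)=C/[C@H]1OC(=O)C(O[Si](C)(C)C(C)(C)C)[C@H]1C(=O)O | intermediate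
20 | 4-(TBS-oxy)-4-methyl-5-oxo-2-dienyl-oxolane-3-carboxylic acid (C1, C2, C15 as in 34; methyl trans to CO2H) | C=C[C@@H](C)[C@H](O[Si](C)(C)C(C)(C)C)CC/C(C)=C/[C@H]1OC(=O)[C@@](C)(O[Si](C)(C)C(C)(C)C)[C@H]1C(=O)O | intermediate
21 | acid chloride of 20 | C=C[C@@H](C)[C@H](O[Si](C)(C)C(C)(C)C)CC/C(C)=C/[C@H]1OC(=O)[C@@](C)(O[Si](C)(C)C(C)(C)C)[C@H]1C(=O)Cl | intermediate
22 | 4-(TBS-oxy)-4-methyl-5-oxo-2-dienyl-oxolane-3-carbaldehyde (C14 aldehyde) | C=C[C@@H](C)[C@H](O[Si](C)(C)C(C)(C)C)CC/C(C)=C/[C@H]1OC(=O)[C@@](C)(O[Si](C)(C)C(C)(C)C)[C@H]1C=O | intermediate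
23 | propargyl bromide (3-bromoprop-1-yne) | C#CCBr | starting material
24 | allenylzinc bromide (propa-1,2-dienylzinc bromide) | C=C=C[Zn]Br | intermediate
25 | homopropargylic alcohol: 22 with C14 as CH(OH)CH2C≡CH (C14 epimers) | C=C[C@@H](C)[C@H](O[Si](C)(C)C(C)(C)C)CC/C(C)=C/[C@H]1OC(=O)[C@@](C)(O[Si](C)(C)C(C)(C)C)[C@H]1C(O)CC#C | intermediate
26 | alkenylalane: (11E)-C11 dimethylalanyl alkene and C14 dimethylaluminium alkoxide from 25 | C=C[C@@H](C)[C@H](O[Si](C)(C)C(C)(C)C)CC/C(C)=C/[C@H]1OC(=O)[C@@](C)(O[Si](C)(C)C(C)(C)C)[C@H]1C(O[Al](C)C)C/C(C)=C/[Al](C)C | intermediate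
27 | (E)-alkenyl iodide: 25 with C11–C13 as CH2–C(CH3)=CH–I (C14 epimers) | C=C[C@@H](C)[C@H](O[Si](C)(C)C(C)(C)C)CC/C(C)=C/[C@H]1OC(=O)[C@@](C)(O[Si](C)(C)C(C)(C)C)[C@H]1C(O)C/C(C)=C/I | intermediate
28 | B-alkyl-9-borabicyclo[3.3.1]nonane from 27, boron on C10 | B1(C2CCCC1CCC2)CC[C@@H](C)[C@H](O[Si](C)(C)C(C)(C)C)CC/C(C)=C/[C@H]1OC(=O)[C@@](C)(O[Si](C)(C)C(C)(C)C)[C@H]1C(O)C/C(C)=C/I | intermediate
29 | (3E,11E)-7,15-bis(TBS-oxy)-14-hydroxycembra-3,11-dien-16,2-olide (C1, C2, C7, C8, C15 as in 34; C14 epimers) | C/C1=C\CC[C@@H](C)[C@H](O[Si](C)(C)C(C)(C)C)CC/C(C)=C/[C@H]2OC(=O)[C@@](C)(O[Si](C)(C)C(C)(C)C)[C@H]2C(O)C1 | intermediate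
30 | (3E,11E)-7,15-bis(TBS-oxy)-14-oxocembra-3,11-dien-16,2-olide | C/C1=C\CC[C@@H](C)[C@H](O[Si](C)(C)C(C)(C)C)CC/C(C)=C/[C@H]2OC(=O)[C@@](C)(O[Si](C)(C)C(C)(C)C)[C@H]2C(=O)C1 | intermediate
31 | (3E,11E)-7,15-dihydroxy-14-oxocembra-3,11-dien-16,2-olide | C/C1=C\CC[C@@H](C)[C@H](O)CC/C(C)=C/[C@H]2OC(=O)[C@@](C)(O)[C@H]2C(=O)C1 | intermediate
32 | C7 perrhenate ester of 31 | C/C1=C\CC[C@@H](C)[C@H](O[Re](=O)(=O)=O)CC/C(C)=C/[C@H]2OC(=O)[C@@](C)(O)[C@H]2C(=O)C1 | intermediate
33 | C3 O-dioxorhenium ester of 34 (pentavalent rhenium) | C/C1=C\CC[C@@H](C)[C@H]2CC[C@@](C)(O2)[C@H](O[Re](=O)=O)[C@H]2OC(=O)[C@@](C)(O)[C@H]2C(=O)C1 | intermediate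
34 | CNP0264573.3, (1S,2S,3R,4R,7R,8R,15S,11E)-4,7-epoxy-3,15-dihydroxy-14-oxocembr-11-en-16,2-olide | C/C1=C\CC[C@@H](C)[C@H]2CC[C@@](C)(O2)[C@H](O)[C@H]2OC(=O)[C@@](C)(O)[C@H]2C(=O)C1 | target

**Step count and risks**

Total step count: 18. Longest linear sequence: 18 steps (1 → 34).

Steps most likely to fail:

1. Step 18. The macrocycle may not reach the chair-like geometry needed for oxygen delivery to the correct alkene face, so facial selectivity may be poor; the allylic lactone may also ionise under the Lewis-acidic rhenium oxide. The fallback sets out from 31 and comes back at 34, and replaces the metal-oxo transfer by ionic chemistry. N-Iodosuccinimide in MeCN at 0 °C should effect anti iodoetherification, with 5-exo attack of the C7 hydroxyl on C4 and iodine on C3, to give the 3-iodo-4,7-epoxide F1 with iodine on the face opposite to the ether oxygen. AgOCOCF3 in wet acetone then ionises the C3–I bond with participation of the neighbouring C2 acyloxy (lactone) oxygen (Woodward–Prévost principle). Hydrolysis of the dioxolanylium ion and re-closure of the five-membered lactone should give 34 with inversion at C3, the same net syn oxygenation.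

2. Step 15. Oligomerisation may outrun ring closure, and the alkylborane may be lost by protodeboronation or β-hydride elimination at palladium. The fallback sets out from 27 and comes back at 29, and avoids the organoboron coupling. Hydroboration of 27 with 9-BBN followed by NaBO3 oxidation gives the C10 primary alcohol F2. I2, PPh3 and imidazole convert the primary hydroxyl selectively into the C10 iodide F3. A nickel-catalysed reductive alkyl–alkenyl cross-electrophile coupling (NiBr2(dme), 4,4'-di-tert-butyl-2,2'-bipyridine, Zn, NaI, DMA, high dilution) then closes C10–C11 with retention of the 11E geometry.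

3. Step 9. The dianion may undergo retro-aldol cleavage or β-elimination, oligomeric ethyl glyoxylate may react sluggishly, and facial control at C1 may be incomplete with an aldehyde electrophile. The fallback sets out from 13 and comes back at 16, and separates C–C bond formation from oxygenation. The dianion of 13 (LDA) is alkylated with ethyl bromoacetate (Fráter–Seebach alkylation, anti to the C2 alkoxide) to give the hydroxy diester F4, which lactonises (PPTS) to the α-unsubstituted lactone F5. Deprotonation of the lactone (LiN(SiMe3)2, −78 °C) and oxidation of the enolate with 2-(phenylsulfonyl)-3-phenyloxaziridine gives 16 as its C15 epimers.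

**Further compounds**

F1 | step 18 | (11E)-4,7-epoxy-15-hydroxy-3-iodo-14-oxocembr-11-en-16,2-olide, iodine on C3 anti to the ether oxygen (3-epi position) | C/C1=C\CC[C@@H](C)[C@H]2CC[C@@](C)(O2)[C@@H](I)[C@H]2OC(=O)[C@@](C)(O)[C@H]2C(=O)C1
F2 | step 15 | C10 primary alcohol from hydroboration–oxidation of 27 | OCC[C@@H](C)[C@H](O[Si](C)(C)C(C)(C)C)CC/C(C)=C/[C@H]1OC(=O)[C@@](C)(O[Si](C)(C)C(C)(C)C)[C@H]1C(O)C/C(C)=C/I
F3 | step 15 | C10 primary iodide (alkyl iodide/alkenyl iodide) | ICC[C@@H](C)[C@H](O[Si](C)(C)C(C)(C)C)CC/C(C)=C/[C@H]1OC(=O)[C@@](C)(O[Si](C)(C)C(C)(C)C)[C@H]1C(O)C/C(C)=C/I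
F4 | step 9 | hydroxy diester: 13 bearing CH2CO2Et on C1, anti to the C2 hydroxyl | C=C[C@@H](C)[C@H](O[Si](C)(C)C(C)(C)C)CC/C(C)=C/[C@@H](O)[C@@H](CC(=O)OCC)C(=O)OC(C)(C)C
F5 | step 9 | tert-butyl 5-oxo-2-dienyl-oxolane-3-carboxylate, 2,3-cis | C=C[C@@H](C)[C@H](O[Si](C)(C)C(C)(C)C)CC/C(C)=C/[C@H]1OC(=O)C[C@H]1C(=O)OC(C)(C)C
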